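**Assumption:** the SMILES is taken literally. In labdane numbering the target is 4α‑CH2OH (C18), 4β‑CH3, 5α‑H, 6β‑OBz, 9β‑H (side chain α, trans to the 10β‑CH3), i.e. a 9‑epi‑labdane.

## Retrosynthetic overview

1. Target ⇐ cross‑metathesis (C13=C14) and Cu‑catalysed coupling (C12–C13) on a C12‑functionalised 9βH‑labd‑8(17)‑ene; the 6β‑oxygen comes from α‑face hydride reduction of a 6‑ketone.
2. Key step: Johnson–Claisen [3,3] rearrangement of a Δ8(9)‑17‑ol forms C9–C11 on the α face (trans to C10‑CH3) and the 8(17)‑methylene at once.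
3. Ring B is rebuilt by an intramolecular Horner–Wadsworth–Emmons closure (C8=C9) of a ring‑A dialdehyde; C8 and C17 come from triethyl phosphonoacetate.
4. Ring A with C4, C5 and C10 is bought as (+)‑dehydroabietic acid; ring C and C8 are excised (benzylic oxidation, α‑acetoxylation, Baeyer–Villiger, RuO4).
5. Ring order: ring A (bought) → ring B (HWE) → C9 and exocyclic alkene (Claisen) → side chain.

## Route

Step 1
Reactants: 1 (+)-dehydroabietic acid
Product: 2 dehydroabietinol
Conditions: LiAlH4, THF, 0 °C → reflux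
Reagents that add atoms: none
Why: Hydride reduction of the hindered C4 acid to the neopentyl alcohol; no stereocentre is touched.

Step 2
Reactants: 2 dehydroabietinol
Product: 3 18-O-triisopropylsilyl dehydroabietinol
Conditions: TIPSOTf, 2,6-lutidine, CH2Cl2, 0 °C
Reagents that add atoms: triisopropylsilyl triflate CC(C)[Si](OS(=O)(=O)C(F)(F)F)(C(C)C)C(C)C
Why: Silyl triflate silylation of the hindered primary alcohol; the TIPS ether is stable to the oxidants, hydrides and heat used later.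

Step 3
Reactants: 3 18-O-triisopropylsilyl dehydroabietinol
Product: 4 18-(triisopropylsilyloxy)abieta-8,11,13-trien-7-one
Conditions: CrO3, 3,5-dimethylpyrazole, CH2Cl2, −20 → 0 °C
Reagents that add atoms: chromium trioxide O=[Cr](=O)=O
Why: Benzylic oxidation at the only secondary benzylic carbon, C7; any attack on the isopropyl C–H is harmless because ring C is excised later.

Step 4
Reactants: 4 18-(triisopropylsilyloxy)abieta-8,11,13-trien-7-one
Product: 5 6α-acetoxy-18-(triisopropylsilyloxy)abieta-8,11,13-trien-7-one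
Conditions: Mn(OAc)3·2H2O, benzene, reflux
Reagents that add atoms: manganese triacetate CC(=O)O[Mn](OC(C)=O)OC(C)=O
Why: α-Acetoxylation of the aryl ketone through its only enol (C6=C7), acetate entering on the less hindered α face; this C6 configuration is provisional and is erased at ketone 14.

Step 5
Reactants: 5 6α-acetoxy-18-(triisopropylsilyloxy)abieta-8,11,13-trien-7-one
Product: 6 seven-membered aryl lactone (O inserted between C7 and C8)
Conditions: mCPBA, CF3CO2H (cat.), CH2Cl2, rt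
Reagents that add atoms: mCPBA OOC(=O)c1cccc(Cl)c1
Why: Baeyer–Villiger oxidation with migration of the electron-rich aryl group; it turns the deactivating aryl ketone into an aryl ester so that ring C can be degraded.

Step 6
Reactants: 6 seven-membered aryl lactone
Product: 7 ring-A diacid (C10–CO2H = C9; C5–CH(OAc)–CO2H = C6/C7)
Conditions: RuCl3·xH2O (cat.), NaIO4, EtOAc/MeCN/H2O, rt
Reagents that add atoms: sodium periodate [Na+].[O-]I(=O)(=O)=O; water O
Why: RuO4 degradation of the aryloxy ring leaves the ipso carbon C9 as CO2H on C10 and, after loss of C8 as CO2, C7 as CO2H; C4, C5 and C10 are untouched.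

Step 7
Reactants: 7 ring-A diacid
Product: 8 ring-A diol (C7–OH and C9–OH)
Conditions: BH3·THF, THF, 0 °C → rt; MeOH quench
Reagents that add atoms: none
Why: Borane reduces carboxylic acids chemoselectively beside the acetate and the silyl ether.

Step 8
Reactants: 8 ring-A diol
Product: 9 ring-A dialdehyde (C7–CHO and C9–CHO)
Conditions: (COCl)2, DMSO, CH2Cl2, −78 °C; i-Pr2NEt
Reagents that add atoms: none
Why: Swern oxidation of both primary alcohols under cold, non-acidic conditions.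

Step 9
Reactants: 9 ring-A dialdehyde
Product: 10 C7-alkylidene phosphonoacetate (E/Z mixture)
Conditions: (EtO)2P(O)CH2CO2Et, TiCl4, pyridine, THF, 0 °C → rt
Reagents that add atoms: triethyl phosphonoacetate CCOC(=O)CP(=O)(OCC)OCC
Why: Lehnert–Knoevenagel condensation occurs only at the unhindered α-acetoxy aldehyde (C7); the neopentyl C9 aldehyde on quaternary C10 does not react.

Step 10
Reactants: 10 C7-alkylidene phosphonoacetate
Product: 12 ethyl 6α-acetoxy-18-(triisopropylsilyloxy)-trans-decal-8-ene-8-carboxylate (labdane numbering; C17 = ester carbon), via phosphonate aldehyde 11 (not isolated)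
Conditions: Hantzsch ester, toluene, 70 °C; then LiCl, DBU, MeCN, rt
Reagents that add atoms: none
Why: Transfer hydrogenation reduces only the doubly activated alkene; the phosphonate then closes ring B onto the C9 aldehyde by an intramolecular Masamune–Roush Horner–Wadsworth–Emmons reaction, and the two equatorial arms on C5 and C10 give the trans-decalin.

Step 11
Reactants: 12 bicyclic enoate
Product: 13 6α,17-diol
Conditions: i-Bu2AlH, CH2Cl2, −78 → 0 °C
Reagents that add atoms: none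
Why: 1,2-Reduction of the conjugated ester to the allylic alcohol with reductive removal of the acetate.

Step 12
Reactants: 13 6α,17-diol
Product: 14 6-oxo-Δ8(9)-17-al
Conditions: Dess–Martin periodinane, CH2Cl2, 0 °C → rt; used at once
Reagents that add atoms: none
Why: Dess–Martin oxidation of both alcohols; the C6 ketone erases the provisional C6 centre, so any C6 epimer formed in steps 8–10 converges here.

Step 13
Reactants: 14 6-oxo-Δ8(9)-17-al
Product: 15 6β,17-diol
Conditions: NaBH4, CeCl3·7H2O, MeOH, −78 → −20 °C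
Reagents that add atoms: none
Why: Luche reduction: 1,2-addition to the enal, and hydride attack on the C6 ketone from the α face because the β face is blocked by the two syn-axial methyls on C4 and C10, giving the axial 6β-alcohol.

Step 14
Reactants: 15 6β,17-diol
Product: 17 ethyl 6β-hydroxy-18-(triisopropylsilyloxy)-13,14,15,16-tetranor-9βH-labd-8(17)-en-12-oate, via mixed ketene acetal 16 (not isolated)
Conditions: MeC(OEt)3, EtCO2H (cat.), xylene, 140 °C
Reagents that add atoms: triethyl orthoacetate CCOC(C)(OCC)OCC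
Why: Johnson–Claisen [3,3]-sigmatropic rearrangement through a chair transition state; the C9–C11 bond forms axially on the α face, anti to the axial C10 methyl, which sets C9 and creates the 8(17)-methylene. The hindered axial 6β-OH does not interfere.

Step 15
Reactants: 17 Claisen ester
Product: 18 6β,12-diol
Conditions: LiAlH4, THF, 0 °C
Reagents that add atoms: none
Why: Ester reduction to the primary alcohol; silyl ether and alkene are inert.

Step 16
Reactants: 18 6β,12-diol
Product: 19 12-iodide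
Conditions: I2, PPh3, imidazole, CH2Cl2, 0 °C
Reagents that add atoms: iodine [I][I]
Why: Appel iodination of the unhindered primary alcohol; the axial, doubly flanked 6β-OH does not react.

Step 17
Reactants: 19 12-iodide
Product: 20 18-(triisopropylsilyloxy)-15-nor-9βH-labda-8(17),13-dien-6β-ol
Conditions: CH2=C(CH3)MgBr (3 equiv), CuI (10 mol %), THF, −20 → 0 °C
Reagents that add atoms: isopropenylmagnesium bromide C=C(C)[Mg]Br
Why: Copper-catalysed sp3–sp2 Grignard cross-coupling (Kochi type) of the primary iodide; one Grignard equivalent is consumed by the hydroxyl.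

Step 18
Reactants: 20 dienol
Product: 21 6β-benzoate of 20
Conditions: BzCl, DMAP, pyridine, 80 °C
Reagents that add atoms: benzoyl chloride O=C(Cl)c1ccccc1
Why: DMAP-catalysed acylation of the only free hydroxyl, forced because it is axial and hindered.

Step 19
Reactants: 21 6β-benzoate
Product: 22 6β-benzoyloxy-18-(triisopropylsilyloxy)-9βH-labda-8(17),13E-dien-15-al
Conditions: crotonaldehyde (5 equiv), second-generation Hoveyda–Grubbs catalyst (H2IMes)Cl2Ru=CH(C6H4-2-OiPr) (10 mol %), CH2Cl2, 40 °C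
Reagents that add atoms: (E)-crotonaldehyde C/C=C/C=O
Why: Olefin cross-metathesis of the acyclic 2-methyl-1-alkene gives the thermodynamically favoured (E)-trisubstituted enal; the hindered ring methylene does not take part.

Step 20
Reactants: 22 silyl-protected enal
Product: 23 target, 6β-benzoyloxy-18-hydroxy-9βH-labda-8(17),13E-dien-15-al
Conditions: HF·pyridine, THF/pyridine, 0 °C → rt
Reagents that add atoms: none
Why: Fluoride cleavage of the silyl ether; benzoate, enal and alkenes are stable to buffered HF.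

## Compound list

1 | (+)-dehydroabietic acid (abieta-8,11,13-trien-18-oic acid; 4α-CO2H, 4β-CH3, 5α-H, 10β-CH3) | C1[C@H]2[C@](C)(C(=O)O)CCC[C@]2(C)c2ccc(C(C)C)cc2C1 | starting material
2 | dehydroabietinol (abieta-8,11,13-trien-18-ol) | C1[C@H]2[C@](C)(CO)CCC[C@]2(C)c2ccc(C(C)C)cc2C1 | intermediate
3 | 18-O-triisopropylsilyl dehydroabietinol | C1[C@H]2[C@](C)(CO[Si](C(C)C)(C(C)C)C(C)C)CCC[C@]2(C)c2ccc(C(C)C)cc2C1 | intermediate
4 | 18-(triisopropylsilyloxy)abieta-8,11,13-trien-7-one | O=C1C[C@H]2[C@](C)(CO[Si](C(C)C)(C(C)C)C(C)C)CCC[C@]2(C)c2ccc(C(C)C)cc21 | intermediate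
5 | 6α-acetoxy-18-(triisopropylsilyloxy)abieta-8,11,13-trien-7-one | O=C1[C@H](OC(C)=O)[C@H]2[C@](C)(CO[Si](C(C)C)(C(C)C)C(C)C)CCC[C@]2(C)c2ccc(C(C)C)cc21 | intermediate
6 | seven-membered aryl lactone of 5 (C7(=O)–O–C8; 6-acetoxy retained) | O=C1[C@H](OC(C)=O)[C@H]2[C@](C)(CO[Si](C(C)C)(C(C)C)C(C)C)CCC[C@]2(C)c2ccc(C(C)C)cc2O1 | intermediate
7 | ring-A diacid: 4-(TIPSOCH2)-4,10-dimethylcyclohexane with C10–CO2H (C9) and C5–CH(OAc)CO2H (C6, C7) | OC(=O)[C@H](OC(C)=O)[C@H]1[C@](C)(CO[Si](C(C)C)(C(C)C)C(C)C)CCC[C@]1(C)C(=O)O | intermediate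
8 | ring-A diol (C7–OH, C9–OH; 6-OAc) | OC[C@H](OC(C)=O)[C@H]1[C@](C)(CO[Si](C(C)C)(C(C)C)C(C)C)CCC[C@]1(C)CO | intermediate
9 | ring-A dialdehyde (C7–CHO, C9–CHO; 6-OAc) | O=C[C@H](OC(C)=O)[C@H]1[C@](C)(CO[Si](C(C)C)(C(C)C)C(C)C)CCC[C@]1(C)C=O | intermediate
10 | C7-alkylidene phosphonoacetate (E/Z mixture) bearing the C9 aldehyde | CCOC(=O)C(=C[C@H](OC(C)=O)[C@H]1[C@](C)(CO[Si](C(C)C)(C(C)C)C(C)C)CCC[C@]1(C)C=O)P(=O)(OCC)OCC | intermediate
11 | saturated phosphonoacetate aldehyde (C8 epimers) | CCOC(=O)C(C[C@H](OC(C)=O)[C@H]1[C@](C)(CO[Si](C(C)C)(C(C)C)C(C)C)CCC[C@]1(C)C=O)P(=O)(OCC)OCC | intermediate (not isolated)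
12 | ethyl 6α-acetoxy-18-(triisopropylsilyloxy)-trans-decal-8-ene-8-carboxylate (4β,10β-dimethyl, 5α-H; C17 ester on C8) | CCOC(=O)C=1C[C@H](OC(C)=O)[C@H]2[C@](C)(CO[Si](C(C)C)(C(C)C)C(C)C)CCC[C@]2(C)C=1 | intermediate
13 | 6α,17-diol of the Δ8(9) bicycle | OCC=1C[C@H](O)[C@H]2[C@](C)(CO[Si](C(C)C)(C(C)C)C(C)C)CCC[C@]2(C)C=1 | intermediate
14 | 6-oxo-Δ8(9)-17-al | O=CC=1CC(=O)[C@H]2[C@](C)(CO[Si](C(C)C)(C(C)C)C(C)C)CCC[C@]2(C)C=1 | intermediate
15 | 6β,17-diol of the Δ8(9) bicycle | OCC=1C[C@@H](O)[C@H]2[C@](C)(CO[Si](C(C)C)(C(C)C)C(C)C)CCC[C@]2(C)C=1 | intermediate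
16 | 17-O-(1-ethoxyvinyl) ether of 15 (mixed ketene acetal) | C=C(OCC)OCC=1C[C@@H](O)[C@H]2[C@](C)(CO[Si](C(C)C)(C(C)C)C(C)C)CCC[C@]2(C)C=1 | intermediate (not isolated)
17 | ethyl 6β-hydroxy-18-(triisopropylsilyloxy)-13,14,15,16-tetranor-9βH-labd-8(17)-en-12-oate | C=C1C[C@@H](O)[C@H]2[C@](C)(CO[Si](C(C)C)(C(C)C)C(C)C)CCC[C@]2(C)[C@@H]1CC(=O)OCC | intermediate
18 | 18-(triisopropylsilyloxy)-13,14,15,16-tetranor-9βH-labd-8(17)-ene-6β,12-diol | C=C1C[C@@H](O)[C@H]2[C@](C)(CO[Si](C(C)C)(C(C)C)C(C)C)CCC[C@]2(C)[C@@H]1CCO | intermediate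
19 | 12-iodo-18-(triisopropylsilyloxy)-13,14,15,16-tetranor-9βH-labd-8(17)-en-6β-ol | C=C1C[C@@H](O)[C@H]2[C@](C)(CO[Si](C(C)C)(C(C)C)C(C)C)CCC[C@]2(C)[C@@H]1CCI | intermediate
20 | 18-(triisopropylsilyloxy)-15-nor-9βH-labda-8(17),13-dien-6β-ol | C=C1C[C@@H](O)[C@H]2[C@](C)(CO[Si](C(C)C)(C(C)C)C(C)C)CCC[C@]2(C)[C@@H]1CCC(C)=C | intermediate
21 | 6β-benzoate of 20 | C=C1C[C@@H](OC(=O)c2ccccc2)[C@H]2[C@](C)(CO[Si](C(C)C)(C(C)C)C(C)C)CCC[C@]2(C)[C@@H]1CCC(C)=C | intermediate
22 | 6β-benzoyloxy-18-(triisopropylsilyloxy)-9βH-labda-8(17),13E-dien-15-al | C=C1C[C@@H](OC(=O)c2ccccc2)[C@H]2[C@](C)(CO[Si](C(C)C)(C(C)C)C(C)C)CCC[C@]2(C)[C@@H]1CC/C(C)=C/C=O | intermediate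
23 | 6β-benzoyloxy-18-hydroxy-9βH-labda-8(17),13E-dien-15-al (CNP0181075.1) | C=C1C[C@@H](OC(=O)c2ccccc2)[C@H]2[C@](C)(CO)CCC[C@]2(C)[C@@H]1CC/C(C)=C/C=O | target

## Step count and risks

Total step count: 20. Longest linear sequence: 20 (1 → 23, fully linear).

Three steps most likely to fail:

Step 10 (transfer hydrogenation of the alkylidene phosphonoacetate beside a free aldehyde, then ring closure). The fallback sets out from diol 8. Appel iodination (I2, PPh3, imidazole) of the less hindered C7 carbinol gives the iodo alcohol F1. Alkylation of NaCH(CO2Et)P(O)(OEt)2 (NaH, DMF, 50 °C) gives the phosphonate alcohol F2. Dess–Martin oxidation of the neopentyl C9 carbinol then gives 11, where the route is rejoined; 11 is closed to 12 with LiCl/DBU as before.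

Step 14 (Claisen rearrangement at a ring carbon next to the quaternary centre; α-face selectivity and the hot, acidic conditions are the concern). The fallback sets out from 15. KH and Bu3SnCH2I etherify the primary allylic alcohol to the stannylmethyl ether F3. n-BuLi at −78 °C triggers a [2,3]-Wittig–Still rearrangement, which also forms the bond axially on the α face but cold and under basic conditions, giving the 9α-hydroxymethyl-8(17)-ene F4. TEMPO/PhI(OAc)2 oxidises only the primary alcohol to the aldehyde F5. Ph3P=CH2 gives the 9α-vinyl compound F6. 9-BBN followed by NaOH/H2O2 hydroborates only the monosubstituted vinyl group and returns to the route at 18.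

Step 19 (cross-metathesis of a 1,1-disubstituted alkene; conversion and E/Z ratio are the concern). The fallback sets out from iodide 19. LiC≡CH·ethylenediamine in DMSO gives the terminal alkyne F7. Negishi carboalumination (Me3Al, Cp2ZrCl2, syn addition), then n-BuLi and (CH2O)n, gives the stereodefined (E)-allylic alcohol F8. MnO2 oxidises only the allylic alcohol to the enal F9. BzCl/DMAP/pyridine then benzoylates the 6β-OH and returns to the route at 22.

## Further compounds

F1 | step 10 | ring-A iodo alcohol (C7–I, C9–OH, 6-OAc) | IC[C@H](OC(C)=O)[C@H]1[C@](C)(CO[Si](C(C)C)(C(C)C)C(C)C)CCC[C@]1(C)CO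
F2 | step 10 | saturated phosphonoacetate with free C9 carbinol | CCOC(=O)C(C[C@H](OC(C)=O)[C@H]1[C@](C)(CO[Si](C(C)C)(C(C)C)C(C)C)CCC[C@]1(C)CO)P(=O)(OCC)OCC
F3 | step 14 | 17-O-(tributylstannylmethyl) ether of 15 | CCCC[Sn](CCCC)(CCCC)COCC=1C[C@@H](O)[C@H]2[C@](C)(CO[Si](C(C)C)(C(C)C)C(C)C)CCC[C@]2(C)C=1
F4 | step 14 | 9α-hydroxymethyl-8(17)-ene (C11 alcohol, 6β-OH) | C=C1C[C@@H](O)[C@H]2[C@](C)(CO[Si](C(C)C)(C(C)C)C(C)C)CCC[C@]2(C)[C@@H]1CO
F5 | step 14 | 9α-formyl-8(17)-ene (C11 aldehyde) | C=C1C[C@@H](O)[C@H]2[C@](C)(CO[Si](C(C)C)(C(C)C)C(C)C)CCC[C@]2(C)[C@@H]1C=O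
F6 | step 14 | 9α-vinyl-8(17)-ene | C=C1C[C@@H](O)[C@H]2[C@](C)(CO[Si](C(C)C)(C(C)C)C(C)C)CCC[C@]2(C)[C@@H]1C=C
F7 | step 19 | terminal alkyne (C13≡C14) with 6β-OH | C=C1C[C@@H](O)[C@H]2[C@](C)(CO[Si](C(C)C)(C(C)C)C(C)C)CCC[C@]2(C)[C@@H]1CCC#C
F8 | step 19 | (13E)-allylic alcohol, 6β,15-diol | C=C1C[C@@H](O)[C@H]2[C@](C)(CO[Si](C(C)C)(C(C)C)C(C)C)CCC[C@]2(C)[C@@H]1CC/C(C)=C/CO
F9 | step 19 | (13E)-enal with free 6β-OH | C=C1C[C@@H](O)[C@H]2[C@](C)(CO[Si](C(C)C)(C(C)C)C(C)C)CCC[C@]2(C)[C@@H]1CC/C(C)=C/C=O
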